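**Retrosynthetic overview**
1. Target ⇐ iodide-induced loss of one ester (as CO2) and ester cleavage from a trans-fused bicyclic β-keto ester ⇐ Dieckmann closure of the cyclopentanone (ring formed last).
2. Ring alkene ⇐ reduction of an enol triflate; the two trans side chains ⇐ two ester-enolate Michael additions, one on a cyclopentenone and one on the enlarged cyclohexenone.
3. 2-Methylcyclohexenone ⇐ one-carbon ring expansion (CH(CH3) insertion with diazoethane) of a cyclopentanone that already holds both quaternary carbons.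
4. Vicinal quaternary carbons ⇐ alkoxide-driven 1,2-shift of a styryl group from a carbinol carbon to the neighbouring enoate carbon, then ester-enolate ethylation; carbinol ⇐ catalytic asymmetric styryl addition to a cyclopentenone ester.
5. Cyclopentenone ester ⇐ cyclopentane-1,3-dione. Ring order: five-membered carbocycle (bought) → enlarged to the cyclohexene ring → cyclopentanone annulated last.

Assumption: the all-trans arrangement of the two cyclopentanone α-substituents (C1, C3 of the target) relative to the ring-fusion bonds is the thermodynamic one; enolate geometries are left undefined in the SMILES.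

**Route**

Step 1
Reactants: 1 cyclopentane-1,3-dione; 2 acetaldehyde
Product: 3 2-ethylcyclopentane-1,3-dione
Conditions: Hantzsch ester, L-proline (10 mol %), CH2Cl2, 23 °C
Reagents that add atoms: none
Why: Proline-catalysed Knoevenagel condensation followed by in situ conjugate hydride transfer from the Hantzsch ester (three-component reductive alkylation) gives clean C-monoethylation of the dione, and no stereocentre is formed.

Step 2
Reactants: 3 2-ethylcyclopentane-1,3-dione
Product: 4 2-ethyl-3-oxocyclopent-1-en-1-yl trifluoromethanesulfonate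
Conditions: Tf2O, Et3N, CH2Cl2, −78 °C
Reagents that add atoms: trifluoromethanesulfonic anhydride, O=S(=O)(OS(=O)(=O)C(F)(F)F)C(F)(F)F
Why: O-Sulfonylation of the enol form of the symmetric dione (enol triflate formation) can give only one vinyl triflate and activates that carbon for cross-coupling.

Step 3
Reactants: 4 2-ethyl-3-oxocyclopent-1-en-1-yl trifluoromethanesulfonate
Product: 5 methyl 2-ethyl-3-oxocyclopent-1-ene-1-carboxylate
Conditions: Pd(OAc)2 (5 mol %), PPh3, CO (1 atm), MeOH, Et3N, DMF, 60 °C
Reagents that add atoms: carbon monoxide, [C-]#[O+]; methanol, CO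
Why: Palladium-catalysed methoxycarbonylation of the vinyl triflate (oxidative addition, CO insertion, methanolysis of the acylpalladium) installs the future carboxyl carbon on the enone β-carbon.

Step 4
Reactants: 5 methyl 2-ethyl-3-oxocyclopent-1-ene-1-carboxylate; 6 phenylacetylene
Product: 9 methyl (3S)-2-ethyl-3-hydroxy-3-[(E)-2-phenylethenyl]cyclopent-1-ene-1-carboxylate, via alkenylzirconocene chloride 7 (not isolated), via alkenyl(methyl)zinc 8 (not isolated)
Conditions: Cp2Zr(H)Cl, CH2Cl2, 23 °C; Me2Zn, toluene, −78 °C; then 5, Ti(OiPr)4 (1.2 equiv), chiral bis(sulfonamide) diol ligand (10 mol %, the enantiomer that gives the 3S alcohol), 23 °C; aq. NH4Cl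
Reagents that add atoms: none
Why: Syn hydrozirconation fixes the E-alkenyl geometry, and transmetalation to zinc with titanium/bis(sulfonamide)-catalysed enantioselective 1,2-alkenylation of the 2-substituted cyclic enone (catalytic asymmetric vinylation of ketones) sets the C3 carbinol centre under ligand control, 1,4-addition being blocked by the fully substituted β-carbon.

Step 5
Reactants: 9 methyl (3S)-2-ethyl-3-hydroxy-3-[(E)-2-phenylethenyl]cyclopent-1-ene-1-carboxylate
Product: 15 methyl (1R,2R)-1,2-diethyl-2-[(E)-2-phenylethenyl]-3-(trimethylsilyloxy)cyclopent-3-ene-1-carboxylate, via potassium alkoxide 10 (not isolated), via potassium ester enolate 11 (not isolated), via potassium ketone enolate 12 (not isolated), via silyl enol ether 13 (not isolated), via lithium ester enolate 14 (not isolated)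
Conditions: KH, 18-crown-6, THF, 0 → 23 °C; Me3SiCl, −78 °C; LiN(iPr)2, −78 → −40 °C; EtI, DMPU, −78 → −20 °C; pH 7 buffer
Reagents that add atoms: chlorotrimethylsilane, C[Si](C)(C)Cl; iodoethane, CCI
Why: Proposed new method: an alkoxide-driven vinylogous semipinacol (anionic 1,2-alkenyl shift) in which the naked potassium alkoxide pushes the styryl group with its bonding pair, on the face it occupies, onto the adjacent β-carbon of the ester-activated alkene, the gain being a C=O bond and an ester enolate that relays a proton to give the ketone enolate, which is capped as its silyl enol ether, so that the carbinol configuration of 9 is transferred intact to the C2 quaternary centre, after which the regenerated ester lithium enolate is ethylated anti to the pseudoaxial styryl group (smaller A-value than ethyl) on the neighbouring quaternary carbon to set C1 with the two ethyl groups cis, the closest known reaction types being the base-mediated α-ketol rearrangement and its vinylogous variants (amine-catalysed vinylogous α-ketol and quinol–enedione shifts) followed by an ordinary ester-enolate alkylation.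

Step 6
Reactants: 15 methyl (1R,2R)-1,2-diethyl-2-[(E)-2-phenylethenyl]-3-(trimethylsilyloxy)cyclopent-3-ene-1-carboxylate
Product: 16 methyl (1R,5R)-1,5-diethyl-4-oxo-5-[(E)-2-phenylethenyl]cyclopent-2-ene-1-carboxylate
Conditions: Pd(OAc)2 (10 mol %), O2 (1 atm), DMSO, 40 °C
Reagents that add atoms: none
Why: Saegusa–Ito oxidation, in which palladation of the regiodefined silyl enol ether and β-hydride elimination give the enone while O2 reoxidises the palladium, introduces the ring double bond without touching the two quaternary centres.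

Step 7
Reactants: 16 methyl (1R,5R)-1,5-diethyl-4-oxo-5-[(E)-2-phenylethenyl]cyclopent-2-ene-1-carboxylate; 17 methyl butanoate
Product: 19 methyl (1R,2R,5R)-1,2-diethyl-5-(1-methoxy-1-oxobutan-2-yl)-3-oxo-2-[(E)-2-phenylethenyl]cyclopentane-1-carboxylate (epimers at the side-chain carbon), via lithium enolate 18 (not isolated)
Conditions: LiN(iPr)2, THF, −78 °C; then 16, −78 → −30 °C; aq. NH4Cl
Reagents that add atoms: none
Why: Michael addition of the ester lithium enolate to the non-enolisable cyclopentenone (1,2-addition is disfavoured at the neopentyl carbonyl) takes place at C2 anti to the pseudoaxial C1 ester and the C5 styryl group, that is on the face of the two ethyl groups, which sets the future C3a centre, while the side-chain centre is left as a mixture because it is epimerisable and is fixed thermodynamically in step 13.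

Step 8
Reactants: 19 methyl (1R,2R,5R)-1,2-diethyl-5-(1-methoxy-1-oxobutan-2-yl)-3-oxo-2-[(E)-2-phenylethenyl]cyclopentane-1-carboxylate
Product: 20 methyl (1R,2R,6R)-1,2-diethyl-6-(1-methoxy-1-oxobutan-2-yl)-4-methyl-3-oxo-2-[(E)-2-phenylethenyl]cyclohexane-1-carboxylate (epimers at C4 and the side-chain carbon)
Conditions: CH3CHN2 (Et2O solution), Sc(OTf)3 (10 mol %), toluene, −78 → −40 °C
Reagents that add atoms: diazoethane, CC=[N+]=[N-]
Why: Lewis acid-catalysed diazoalkane–ketone homologation (Tiffeneau–Demjanov-type ring expansion) in which diazoethane adds to the Sc(OTf)3-activated ketone and the CH2 group, not the quaternary carbon, undergoes the 1,2-shift with loss of N2, so that CH(CH3) is inserted between the carbonyl and the CH2 and the new methine (a mixture) becomes sp2 in step 9.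

Step 9
Reactants: 20 methyl (1R,2R,6R)-1,2-diethyl-6-(1-methoxy-1-oxobutan-2-yl)-4-methyl-3-oxo-2-[(E)-2-phenylethenyl]cyclohexane-1-carboxylate
Product: 21 methyl (1R,2R,6R)-1,2-diethyl-6-(1-methoxy-1-oxobutan-2-yl)-4-methyl-3-oxo-2-[(E)-2-phenylethenyl]cyclohex-4-ene-1-carboxylate
Conditions: IBX, 4-methoxypyridine N-oxide, DMSO, 40 °C
Reagents that add atoms: none
Why: IBX dehydrogenation of the ketone through its only possible enol, the one towards the methyl-bearing carbon, gives the 2-methylcyclohex-2-enone and merges the methine epimers.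

Step 10
Reactants: 21 methyl (1R,2R,6R)-1,2-diethyl-6-(1-methoxy-1-oxobutan-2-yl)-4-methyl-3-oxo-2-[(E)-2-phenylethenyl]cyclohex-4-ene-1-carboxylate; 22 methyl propanoate
Product: 25 methyl (1R,2R,5R,6R)-1,2-diethyl-6-(1-methoxy-1-oxobutan-2-yl)-5-(1-methoxy-1-oxopropan-2-yl)-4-methyl-2-[(E)-2-phenylethenyl]-3-[(trifluoromethanesulfonyl)oxy]cyclohex-3-ene-1-carboxylate (epimers at both side-chain carbons), via lithium enolate 23 (not isolated), via adduct enolate 24 (not isolated)
Conditions: LiN(iPr)2, THF, −78 °C; then 21, −78 → −40 °C; PhNTf2, −78 → 0 °C; aq. NH4Cl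
Reagents that add atoms: N-phenylbis(trifluoromethanesulfonimide), O=S(=O)(N(c1ccccc1)S(=O)(=O)C(F)(F)F)C(F)(F)F
Why: A second ester-enolate Michael addition occurs at C5 anti to the neighbouring C6 side chain (trans-3,4 relationship, sets the future C7a centre), and O-triflation of the regiospecifically formed tetrasubstituted enolate (conjugate addition–enolate trapping) fixes the position of the future ring alkene.

Step 11
Reactants: 25 the enol triflate of step 10
Product: 26 methyl (1R,2S,5R,6R)-1,2-diethyl-6-(1-methoxy-1-oxobutan-2-yl)-5-(1-methoxy-1-oxopropan-2-yl)-4-methyl-2-[(E)-2-phenylethenyl]cyclohex-3-ene-1-carboxylate (epimers at both side-chain carbons)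
Conditions: Pd(OAc)2 (5 mol %), PPh3, HCO2H, Et3N, DMF, 60 °C
Reagents that add atoms: none
Why: Palladium-catalysed formate reduction of the enol triflate (oxidative addition, formate exchange, decarboxylation, reductive elimination) replaces the triflate by hydrogen without moving the double bond or touching the styrene.

Step 12
Reactants: 26 the cyclohexene triester of step 11
Product: 27 dimethyl (3aR,4R,5S,7aS)-3,4,5-triethyl-1,7-dimethyl-2-oxo-5-[(E)-2-phenylethenyl]-2,3,3a,4,5,7a-hexahydro-1H-indene-1,4-dicarboxylate (epimers at C1 and C3)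
Conditions: KN(SiMe3)2 (2.2 equiv), THF, −78 → 0 °C; aq. NH4Cl
Reagents that add atoms: none
Why: Dieckmann condensation in which the less hindered propanoate α-carbon attacks the butanoate ester carbonyl closes the trans-fused cyclopentanone across the two side chains whose trans relationship was set in steps 7 and 10, the second equivalent of base enolising the new ketone so that the closure is irreversible, and the alternative mode of closure would converge in step 13.

Step 13
Reactants: 27 the bicyclic β-keto diester of step 12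
Product: 28 (1S,3S,3aR,4R,5S,7aR)-3,4,5-triethyl-1,7-dimethyl-2-oxo-5-[(E)-2-phenylethenyl]-2,3,3a,4,5,7a-hexahydro-1H-indene-4-carboxylic acid (target)
Conditions: LiI, DMF, 130 °C; then DBU (0.2 equiv), 23 °C; aq. HCl
Reagents that add atoms: none
Why: Iodide cleaves both methyl esters by SN2 attack at the methyl groups (Krapcho-type dealkoxycarbonylation of the β-keto ester with loss of CO2 and demethylation of the hindered neopentyl ester), and base equilibration then places the α-methyl and α-ethyl groups trans to their ring-fusion neighbours, the thermodynamically preferred all-trans cyclopentanone, to give the target.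

**Compound list**
1 | cyclopentane-1,3-dione | O=C1CCC(=O)C1 | starting material
2 | acetaldehyde | CC=O | starting material
3 | 2-ethylcyclopentane-1,3-dione | CCC1C(=O)CCC1=O | intermediate
4 | 2-ethyl-3-oxocyclopent-1-en-1-yl trifluoromethanesulfonate | CCC1=C(OS(=O)(=O)C(F)(F)F)CCC1=O | intermediate
5 | methyl 2-ethyl-3-oxocyclopent-1-ene-1-carboxylate | CCC1=C(C(=O)OC)CCC1=O | intermediate
6 | phenylacetylene | C#Cc1ccccc1 | starting material
7 | chlorobis(cyclopentadienyl)[(E)-2-phenylethenyl]zirconium | Cl[Zr](/C=C/c1ccccc1)(C1C=CC=C1)C1C=CC=C1 | intermediate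
8 | methyl[(E)-2-phenylethenyl]zinc | C[Zn]/C=C/c1ccccc1 | intermediate
9 | methyl (3S)-2-ethyl-3-hydroxy-3-[(E)-2-phenylethenyl]cyclopent-1-ene-1-carboxylate | CCC1=C(C(=O)OC)CC[C@]1(O)/C=C/c1ccccc1 | intermediate
10 | potassium alkoxide of 9 | CCC1=C(C(=O)OC)CC[C@]1([O-])/C=C/c1ccccc1.[K+] | intermediate
11 | potassium ester enolate of methyl (2R)-2-ethyl-3-oxo-2-[(E)-2-phenylethenyl]cyclopentane-1-carboxylate | CC[C@]1(/C=C/c2ccccc2)C(=O)CCC1=C([O-])OC.[K+] | intermediate
12 | potassium ketone enolate of methyl (2R)-2-ethyl-3-oxo-2-[(E)-2-phenylethenyl]cyclopentane-1-carboxylate (C1 epimers) | CC[C@]1(/C=C/c2ccccc2)C([O-])=CCC1C(=O)OC.[K+] | intermediate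
13 | methyl (2R)-2-ethyl-2-[(E)-2-phenylethenyl]-3-(trimethylsilyloxy)cyclopent-3-ene-1-carboxylate (C1 epimers) | CC[C@]1(/C=C/c2ccccc2)C(O[Si](C)(C)C)=CCC1C(=O)OC | intermediate
14 | lithium ester enolate of 13 | CC[C@]1(/C=C/c2ccccc2)C(O[Si](C)(C)C)=CCC1=C([O-])OC.[Li+] | intermediate
15 | methyl (1R,2R)-1,2-diethyl-2-[(E)-2-phenylethenyl]-3-(trimethylsilyloxy)cyclopent-3-ene-1-carboxylate | CC[C@]1(/C=C/c2ccccc2)C(O[Si](C)(C)C)=CC[C@@]1(CC)C(=O)OC | intermediate
16 | methyl (1R,5R)-1,5-diethyl-4-oxo-5-[(E)-2-phenylethenyl]cyclopent-2-ene-1-carboxylate | CC[C@]1(/C=C/c2ccccc2)C(=O)C=C[C@@]1(CC)C(=O)OC | intermediate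
17 | methyl butanoate | CCCC(=O)OC | starting material
18 | lithium enolate of methyl butanoate | CCC=C([O-])OC.[Li+] | intermediate
19 | methyl (1R,2R,5R)-1,2-diethyl-5-(1-methoxy-1-oxobutan-2-yl)-3-oxo-2-[(E)-2-phenylethenyl]cyclopentane-1-carboxylate (side-chain epimers) | CC[C@]1(/C=C/c2ccccc2)C(=O)C[C@H](C(CC)C(=O)OC)[C@@]1(CC)C(=O)OC | intermediate
20 | methyl (1R,2R,6R)-1,2-diethyl-6-(1-methoxy-1-oxobutan-2-yl)-4-methyl-3-oxo-2-[(E)-2-phenylethenyl]cyclohexane-1-carboxylate (epimers at C4 and side chain) | CC[C@]1(/C=C/c2ccccc2)C(=O)C(C)C[C@H](C(CC)C(=O)OC)[C@@]1(CC)C(=O)OC | intermediate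
21 | methyl (1R,2R,6R)-1,2-diethyl-6-(1-methoxy-1-oxobutan-2-yl)-4-methyl-3-oxo-2-[(E)-2-phenylethenyl]cyclohex-4-ene-1-carboxylate (side-chain epimers) | CC[C@]1(/C=C/c2ccccc2)C(=O)C(C)=C[C@H](C(CC)C(=O)OC)[C@@]1(CC)C(=O)OC | intermediate
22 | methyl propanoate | CCC(=O)OC | starting material
23 | lithium enolate of methyl propanoate | CC=C([O-])OC.[Li+] | intermediate
24 | lithium enolate (ring C3 oxide, C3=C4) formed by conjugate addition of 23 to 21 | CC[C@]1(/C=C/c2ccccc2)C([O-])=C(C)[C@@H](C(C)C(=O)OC)[C@H](C(CC)C(=O)OC)[C@@]1(CC)C(=O)OC.[Li+] | intermediate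
25 | methyl (1R,2R,5R,6R)-1,2-diethyl-6-(1-methoxy-1-oxobutan-2-yl)-5-(1-methoxy-1-oxopropan-2-yl)-4-methyl-2-[(E)-2-phenylethenyl]-3-[(trifluoromethanesulfonyl)oxy]cyclohex-3-ene-1-carboxylate | CC[C@]1(/C=C/c2ccccc2)C(OS(=O)(=O)C(F)(F)F)=C(C)[C@@H](C(C)C(=O)OC)[C@H](C(CC)C(=O)OC)[C@@]1(CC)C(=O)OC | intermediate
26 | methyl (1R,2S,5R,6R)-1,2-diethyl-6-(1-methoxy-1-oxobutan-2-yl)-5-(1-methoxy-1-oxopropan-2-yl)-4-methyl-2-[(E)-2-phenylethenyl]cyclohex-3-ene-1-carboxylate | CC[C@]1(/C=C/c2ccccc2)C=C(C)[C@@H](C(C)C(=O)OC)[C@H](C(CC)C(=O)OC)[C@@]1(CC)C(=O)OC | intermediate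
27 | dimethyl (3aR,4R,5S,7aS)-3,4,5-triethyl-1,7-dimethyl-2-oxo-5-[(E)-2-phenylethenyl]-2,3,3a,4,5,7a-hexahydro-1H-indene-1,4-dicarboxylate (epimers at C1 and C3) | CC[C@]1(/C=C/c2ccccc2)C=C(C)[C@@H]3[C@@H]([C@@]1(CC)C(=O)OC)C(CC)C(=O)C3(C)C(=O)OC | intermediate
28 | (1S,3S,3aR,4R,5S,7aR)-3,4,5-triethyl-1,7-dimethyl-2-oxo-5-[(E)-2-phenylethenyl]-2,3,3a,4,5,7a-hexahydro-1H-indene-4-carboxylic acid | CC[C@@H]1C(=O)[C@@H](C)[C@@H]2C(C)=C[C@@](/C=C/c3ccccc3)(CC)[C@](CC)(C(=O)O)[C@H]21 | target

**Step count**
Total steps: 13. Longest linear sequence: 13 (1 → 28); compounds 6, 17 and 22 enter as bought materials.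

**Steps most likely to fail, with fallbacks**

Step 5 (the proposed new 1,2-shift). The alkoxide-driven shift may be slow or reversible, and the face selectivity of the ethylation next to a carbon bearing ethyl and styryl is uncertain. The fallback uses known chemistry only: it makes the ester-bearing quaternary carbon first and the second one by a Lewis acid-mediated 1,2-acyl shift with ring contraction. It sets out from 17 and comes back at 16. The lithium enolate 18 is acylated with propanoyl chloride to give methyl 2-ethyl-3-oxopentanoate F1. An enantioselective Michael addition to but-3-en-2-one (cinchona-derived bifunctional amine catalyst) gives methyl (2R)-2-ethyl-5-oxo-2-propanoylhexanoate F2. Pyrrolidinium acetate closes it to methyl (1R)-1,2-diethyl-4-oxocyclohex-2-ene-1-carboxylate F3 (Robinson annulation). t-BuOOH/DBU epoxidises the enone on the face of the ester to give methyl 1,2-diethyl-5-oxo-7-oxabicyclo[4.1.0]heptane-2-carboxylate F4 (oxirane cis to the ester). BF3·OEt2 opens the oxirane at the tertiary carbon and the ring acyl carbon migrates, contracting the ring to methyl (1R,2S)-1,2-diethyl-2-formyl-3-oxocyclopentane-1-carboxylate F5. Wittig olefination of the aldehyde with benzylidenetriphenylphosphorane, then iodine-catalysed isomerisation to the E-alkene, gives methyl (1R,2R)-1,2-diethyl-3-oxo-2-[(E)-2-phenylethenyl]cyclopentane-1-carboxylate F6. IBX dehydrogenation of F6 gives 16.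

Step 7 (first Michael addition). The β-carbon is neopentyl and the face selectivity rests on a small steric difference between the ester and the ethyl group. The fallback sets the ring stereocentre by catalyst-controlled C–H instead of C–C bond formation; it sets out from 16 and comes back at 19. The addition of 18 to 16 is run as before, but the ring enolate is quenched with PhSeBr to give methyl 1,2-diethyl-5-(1-methoxy-1-oxobutan-2-yl)-3-oxo-2-[(E)-2-phenylethenyl]-4-(phenylselanyl)cyclopentane-1-carboxylate F7 (quaternary centres as in 16; the other ring centres are irrelevant). H2O2 oxidation and selenoxide elimination give methyl 1,5-diethyl-2-(1-methoxy-1-oxobutan-2-yl)-4-oxo-5-[(E)-2-phenylethenyl]cyclopent-2-ene-1-carboxylate F8. A ligand-controlled conjugate reduction (CuH generated from Cu(OAc)2, a chiral bisphosphine and polymethylhydrosiloxane) then delivers hydride to the ring β-carbon from the face chosen by the ligand and gives 19.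

Step 8 (ring expansion). The ketone is hindered, diazoethane is awkward to handle, and over-homologation or migration of the wrong carbon is possible. The fallback is a carbenoid ring enlargement; it sets out from 19 and comes back at 20. The lithium carbenoid made from 1,1-dibromoethane and LiN(iPr)2 adds to the ring ketone to give methyl 3-(1,1-dibromoethyl)-1,2-diethyl-3-hydroxy-5-(1-methoxy-1-oxobutan-2-yl)-2-[(E)-2-phenylethenyl]cyclopentane-1-carboxylate F9. n-BuLi at −95 °C effects bromine–lithium exchange, and the β-oxido carbenoid rearranges with migration of the ring CH2 group; protonation gives 20.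

**Further compounds**
F1 | step 5 | methyl 2-ethyl-3-oxopentanoate | CCC(=O)C(CC)C(=O)OC
F2 | step 5 | methyl (2R)-2-ethyl-5-oxo-2-propanoylhexanoate | CCC(=O)[C@@](CC)(CCC(C)=O)C(=O)OC
F3 | step 5 | methyl (1R)-1,2-diethyl-4-oxocyclohex-2-ene-1-carboxylate | CCC1=CC(=O)CC[C@@]1(CC)C(=O)OC
F4 | step 5 | methyl 1,2-diethyl-5-oxo-7-oxabicyclo[4.1.0]heptane-2-carboxylate (oxirane cis to the ester) | CC[C@]12O[C@H]1C(=O)CC[C@@]2(CC)C(=O)OC
F5 | step 5 | methyl (1R,2S)-1,2-diethyl-2-formyl-3-oxocyclopentane-1-carboxylate | CC[C@]1(C=O)C(=O)CC[C@@]1(CC)C(=O)OC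
F6 | step 5 | methyl (1R,2R)-1,2-diethyl-3-oxo-2-[(E)-2-phenylethenyl]cyclopentane-1-carboxylate | CC[C@]1(/C=C/c2ccccc2)C(=O)CC[C@@]1(CC)C(=O)OC
F7 | step 7 | methyl 1,2-diethyl-5-(1-methoxy-1-oxobutan-2-yl)-3-oxo-2-[(E)-2-phenylethenyl]-4-(phenylselanyl)cyclopentane-1-carboxylate | CC[C@]1(/C=C/c2ccccc2)C(=O)C([Se]c2ccccc2)C(C(CC)C(=O)OC)[C@@]1(CC)C(=O)OC
F8 | step 7 | methyl 1,5-diethyl-2-(1-methoxy-1-oxobutan-2-yl)-4-oxo-5-[(E)-2-phenylethenyl]cyclopent-2-ene-1-carboxylate | CC[C@]1(/C=C/c2ccccc2)C(=O)C=C(C(CC)C(=O)OC)[C@@]1(CC)C(=O)OC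
F9 | step 8 | methyl 3-(1,1-dibromoethyl)-1,2-diethyl-3-hydroxy-5-(1-methoxy-1-oxobutan-2-yl)-2-[(E)-2-phenylethenyl]cyclopentane-1-carboxylate | CC[C@]1(/C=C/c2ccccc2)C(O)(C(C)(Br)Br)C[C@H](C(CC)C(=O)OC)[C@@]1(CC)C(=O)OC
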